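The question before me was which change to the west flask the next run should carry: the coupling partner doubled, or the free catalyst cut to 0.015 mM. Both were to be judged by the rate of making target at the conversion asked about.

in all of them: coupling partner 20.4 mM; free catalyst 0.17 mM

| charge | starting material | second substrate | remark |
|---|---|---|---|
| west | 17 mM | 17 mM | the very flask that is asked about, followed so far |
| south-east | 34 mM | 17 mM | run made earlier |
| flask | 17 mM | 17.0 mM |  |

- west (time / min: target / %, starting material / %): 1.00: 1.1, 80.9; 1.33: 2.1, 77.0; 2.00: 2.0, 68.4; 3.00: 3.1, 58.5; 5.00: 5.0, 44.6; 8.00: 6.2, 34.6; 12.0: 8.8, 25.5
- south-east (time / min: target / %, starting material / %): 1.50: 0.9, 60.2; 4.00: 2.1, 36.1; 8.00: 4.4, 20.8; 12.0: 6.6, 16.1; 15.0: 6.5, 12.1; 20.0: 6.2, 9.0; 30.0: 8.2, 5.8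

(scatter of a reading: 0.5 percentage points)

* factor on the rate of making target when 10% of the starting material are converted if coupling partner is charged twice over
* factor on the rate when 10% of the starting material are converted if free catalyst is charged at 0.015 mM instead

- what was read earlier has a scatter of 0.5 percentage points, one standard deviation
- no earlier run changes the charge of free catalyst; that part of a forecast is a guess
- no earlier run changes the charge of coupling partner; that part of a forecast is a guess

I needed one number from these readings, so I took the target made per minute per unit of catalyst charged, the turnover frequency. In the west run, at 8.00 min:

turnover = 1.05 mM / (8.00 min × 0.17 mM) = 0.775 /min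

In the south-east run, at the same time, 8.00 min, with 34 mM of starting material against 17 mM:

turnover = 1.10 /min

As read, the south-east run turned over more than the west run, by the factor 1.42, against a factor of 2.00 in the charge of starting material, so by my reckoning the turnover rose with that charge, but less than in proportion. If the west turnover also held at the lower catalyst charge, the rate would fall by the factor 0.0882, to 0.0116 mM/min. That cost could be reckoned, but neither run had changed the coupling partner. I therefore decided to leave the catalyst at 0.17 mM and to double the coupling partner in the next run.

The forecast gave 1.5 for the doubled partner, with a range of 0.9 to 2.1, and 0.09 for the cut catalyst, with a range of 0.03 to 0.3. Its remark on the first was: “The coupling partner is untested”.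

The simulation gave 1.99 for the doubled partner and 0.0887 for the cut catalyst.

    starting material + free catalyst ⇌ catalyst intermediate A (K = 36.0 /M, k = 3200 /M/min)
    coupling partner + catalyst intermediate A → free catalyst + target (k = 240 /M/min)
    second substrate + free catalyst ⇌ catalyst intermediate B (K = 34.0 /M, k = 480 /M/min)
    coupling partner + catalyst intermediate B → free catalyst + second product (k = 120 /M/min)
    2 starting material → homo dimer (k = 6.20 /M/min)

At 0.481 min the west flask turned over 1.26 /min per catalyst, against my 0.775 /min, which was a mean up to 8.00 min. The flask with the cut catalyst turned over 1.27 /min, while doubling the partner raised the turnover to 2.51 /min, a larger gain than the forecast's. Part of what kept the apparent order in second substrate of the west flask at −0.24 at that conversion was the backward run from catalyst intermediate B to second substrate and free catalyst: run without that step, the west flask showed an order of −0.77.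

All runs were computed for an exercise, noise included.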